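Time has stopped mattering by the first reading: Friday's target stands at 40.5% at 0.250 d and at 41.2% at 3.00 d, with a scatter of 0.5 percentage points. So we look for the plateau of the new flask and for what ended it.

in all of them: free catalyst 12 mol%
- Friday's: substrate 0.10 M; partner 1.3 equiv; second catalyst 0.025 mol%; run made earlier
- Sunday's: substrate 0.10 M; partner 1.3 equiv; second catalyst 0.1 mol%; run made earlier
- Thursday's: substrate 0.20 M; partner 1.3 equiv; second catalyst 0.05 mol%; run made earlier
- flask: substrate 0.10 M; partner 1.30 equiv; second catalyst 0.05 mol%; time 4.0 d

- Friday's (time / d: substrate / %, target / %): 0.250: 15.7, 40.5; 0.500: 16.4, 41.6; 0.833: 15.6, 40.4; 1.67: 16.6, 41.2; 3.00: 16.3, 41.2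
- Sunday's (time / d: substrate / %, target / %): 0.250: 8.8, 68.2; 0.833: 8.3, 67.9; 1.67: 8.1, 68.3; 2.50: 8.9, 68.1; 3.00: 8.8, 68.7
- Thursday's (time / d: substrate / %, target / %): 0.250: 4.2, 85.0; 0.500: 3.6, 85.2; 0.833: 4.4, 86.1; 1.67: 3.9, 85.7; 3.00: 3.4, 86.1

(each reading ± 0.5 percentage points)

- which holds at 4.0 d: what has brought the reaction to rest, or that it has not come to rest (all of the substrate has reacted / no working catalyst is left / the partner has run out first / forward and back rates have come level / it is still moving)
- conversion of substrate at 4.0 d
- amount of target at 4.0 d, in percent of the substrate charged

- a reading or a percentage of target counts all its forms, free or not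
- the reaction counts as stopped when no species that holds the substrate changes by six tenths of a point or more over the second half of the time

Friday's mean target is 41.0% and Sunday's is 68.2%, so Friday's charge of partner leaves 0.890 equivalents not read as target, and Sunday's leaves 0.618. We suppose that partner also decays by itself and is the limiting reagent. It then has two exits, and its own concentration stands in both rates and cancels. At this one substrate concentration, each wasted equivalent then buys target in proportion to the second catalyst and to the substrate not yet target. Integrated, the depth, the logarithm of charge over what is not yet target, grows in step with wasted partner.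

Friday's depth is 0.527 and Sunday's is 1.15. Depth per waste should rise 4.00-fold with the loading, but it rises 3.14-fold. That is the weak link. We suppose that some partner decays before the unread form of the substrate has built up, and we count that part as buying nothing. Taking off a lead that restores the proportion gives 0.293 equivalents, 22.5% of the charge. The catch, depth per equivalent wasted after the lead, is then 0.882 at Friday's loading.

The new flask has twice that loading, so its catch is 1.76, with 1.01 equivalents of useful partner. Midway between the runs, 54.6% needs depth 0.790, and the partner supplies 0.814. One correction gives 55.2%. Friday's substrate reads 27.3% of what is not target, so, taking that share over, we commit to a conversion of 87.8%, and we name the partner as what has brought the new flask to rest.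

The forecast says no working catalyst is left, 88% and 55%, holding that “I→target then stops when the second catalyst dies”.

In the flask the partner has run out first, with a conversion of 87.6% and target at 55.4%.

    partner + second catalyst + intermediate → second catalyst + target (k = 8300 M⁻² min⁻¹)
    target ⇌ isomer of the product (K = 1.30, k = 0.0660 min⁻¹)
    partner → decomposed reagent (k = 0.0160 min⁻¹)
    substrate + free catalyst ⇌ free catalyst + intermediate (K = 2.40, k = 4.70 M⁻¹ min⁻¹)
    crystals ⇌ target, rate k5*(cs5 - [target]) while solid is left; crystals form when [target] > cs5 (solubility = 1.90 mM, k = 2.00 min⁻¹)

In the flask partner stands at 0% of its charge, decomposed reagent at 0.0721 M, which is 0.721 equivalents, and the isomer of the product at 2.47%, so together they make 0.746 equivalents not standing as target. At this target the catch asks for 0.750 equivalents wasted, lead included. With 0.780 equiv of partner, the same flask otherwise, useful partner is 0.604 equivalents. Starting in proportion at 33.1%, one correction gives 35.6%, and that flask holds 35.8%.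

Readings and results were generated by integration with made-up constants; scatter was added.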